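Which of the three flasks, held at 35 °C, 60 °C and 85 °C, gives the purest E among E and D? In each, the enantiomers L and X take up Z as it is fed, over the single-handed catalyst Q. I keep the books on theta, which runs at the temperature of the north-west run.

in all of them: L 0.10 M; X 0.10 M; Q 2.5 mol%
- east: Z 2.8 equiv (fed, over 25 h); temperature 30 °C; run made earlier; the fed solution adds 0.10 times the starting volume
- north-west: Z 4.4 equiv (fed, over 25 h); temperature 60 °C; run made earlier; the fed solution adds 0.10 times the starting volume
- beta: Z 2.00 equiv (fed, over 25 h); temperature 35 °C; the fed solution adds 0.10 times the starting volume; time 25 h
- theta: Z 2.00 equiv (fed, over 25 h); temperature 60 °C; the fed solution adds 0.10 times the starting volume; time 25 h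
- epsilon: Z 2.00 equiv (fed, over 25 h); temperature 85 °C; the fed solution adds 0.10 times the starting volume; time 25 h

- east (time / h: E / %, D / %): 1.50: 0.6, 0; 4.00: 1.6, 1.4; 8.00: 6.1, 2.3; 20.0: 25.0, 2.6
- north-west (time / h: E / %, D / %): 1.33: 2.7, 0.7; 3.00: 9.7, 0.9; 4.00: 16.2, 1.1; 6.00: 23.5, 1.3

(readings scatter by 1 percentage point)

- which flask leads in share of E in all that became E or D ("all alike" within 1.5 percentage points) (beta / theta / epsilon / all alike)
- share of E in all that became E or D, beta
- share of E in all that became E or D, theta
- share of E in all that became E or D, epsilon

- Q is single-handed; L and X are mirror images of each other, charged as a racemate, each of them at the stated concentration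
- every charge counts on the volume at the start, and the solution that is fed holds the whole dose

I open two accounts, each holding half of the pool charged. L pays into E, X pays into D, and for now I book no transfer between them. In the last north-west row the L account has paid 23.5 % and the X account 1.3 %, so the logarithms of what remains stand in the ratio

24.1.

This is the selectivity factor, the logarithm of the fraction of L left divided by that of the fraction of X left, and it lets me write one account from the other. It is a rough reading: D stands against a scatter of 1 percentage point, and the last east row, at 30 °C, gives 13.0. I carry the north-west value for its temperature.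

To close theta's books I need to know how far L goes. As my own rough assumption, I take Z as fed, with none used and Q unchanged, so that the logarithm of L left grows with the dose rate times the time squared. Scaling the north-west row to theta at 25 h gives a logarithm of 5.01, and the accounts close as follows:

L account: 49.7 % into E, 0.334 % left
X account: 9.39 % into D, 40.6 % left
Share of E: 84.1 %

The forecast names beta as the leader, with 91.5 %, 87 % and 75 % for beta, theta and epsilon, saying of theta that “L is essentially consumed, so X begins to react”. My books put theta lower than its figure.

The flasks give 94.1 % for beta, 87.2 % for theta and 87.8 % for epsilon, so beta leads and the forecast's 75 % for epsilon is the figure that parts. Z + Q + L → Q + E (k = 28.0 /M²/min, Ea = 61.0 kJ/mol); Z + Q + X → Q + D (k = 1.40 /M²/min, Ea = 69.0 kJ/mol); L ⇌ X (k = 4.40 × 10⁻⁵ /min, Ea = 119 kJ/mol); Z + Q → J (k = 0.00180 /M/min, Ea = 65.0 kJ/mol); 2 Z → G (k = 0.00280 /M/min, Ea = 91.0 kJ/mol); (constants at 60 °C)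

Epsilon holds 68.0 % of E at 25.0 h, more than the 50.0 % of the pool charged as L, and with the L still there its account is overdrawn by 21 points, while the passing of L into X speeds up by a factor of 650 from the coldest flask to the hottest. The carried factor, applied to the simulated L left at the same temperature as its reading, gives theta 89.2 % against 87.2 %, and a flask like theta but with 0.500 equiv of Z 95.1 % against 94.1 %.

Readings and results were generated by integration with made-up constants; scatter was added.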